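**Plan**
1. Retrosynthesis (drimane numbering: ring A = C1–C5 + C10, ring B = C5–C10, C11 on C9, C12 on C8): cut the C1 ester, return the two formyl groups to an 11,12-diol, reduce C1 to a ketone, then open both carbocycles at once by cutting C2–C3 and C5–C10 of ring A.
2. Enabling feature: the C1 carbonyl is flanked by C2 and C10, both enolisable, and the quaternary C4 is flanked by C3 and C5. With C3 as an aldehyde and C5 as the δ-carbon of the C12 ester (conjugated through C7=C8 and C5=C6), an α,α′-annulation of the C1 ketone can close ring B and then ring A in one operation.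
3. Forward: Morita–Baylis–Hillman adduct of tert-butyl acrylate, asymmetric allylic alkylation with 3-methylpentane-2,4-dione (sets C9), Heck coupling with an iodo-enal to the open-chain dienoate, then deacetylative 1,6-Michael/aldol condensation to the decalin.
4. Stereochemistry: C9 from the cinchona amine catalyst; C5 and C10 from C9 in the chair-like ring-B closure (three carbon arms equatorial, methyl axial); C1 from axial hydride delivery to the 1-ketone.
5. Endgame: C2=C3 hydrogenation, LiAlH4 reduction, silylation of the primary hydroxyl, cinnamoylation at O1, desilylation, Swern oxidation.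

Key step: step 7

Remark: (DHQD)2PHAL is assumed to deliver the (R) centre in step 3; if the sense proves opposite, its pseudoenantiomer (DHQ)2PHAL takes its place.

Step 1
Reactants: 1 tert-butyl prop-2-enoate; 2 2-[(tert-butyldimethylsilyl)oxy]acetaldehyde
Product: 3 tert-butyl 4-[(tert-butyldimethylsilyl)oxy]-3-hydroxy-2-methylidenebutanoate (racemic)
Conditions: DABCO (1 equiv), dioxane/H2O (1:1), rt
Reagents that add atoms: none
Why: Morita–Baylis–Hillman reaction of an acrylate with a reactive α-alkoxy aldehyde; the carbinol centre forms racemic and is erased in step 3.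

Step 2
Reactants: 3 tert-butyl 4-[(tert-butyldimethylsilyl)oxy]-3-hydroxy-2-methylidenebutanoate
Product: 4 tert-butyl 3-[(tert-butoxycarbonyl)oxy]-4-[(tert-butyldimethylsilyl)oxy]-2-methylidenebutanoate (racemic)
Conditions: Boc2O, DMAP (10 mol %), CH2Cl2, 0 °C to rt
Reagents that add atoms: di-tert-butyl dicarbonate (Boc2O), CC(C)(C)OC(=O)OC(=O)OC(C)(C)C
Why: DMAP-catalysed carbonate formation turns the allylic hydroxyl into the leaving group needed for Lewis-base-catalysed substitution.

Step 3
Reactants: 4 tert-butyl 3-[(tert-butoxycarbonyl)oxy]-4-[(tert-butyldimethylsilyl)oxy]-2-methylidenebutanoate; 5 3-methylpentane-2,4-dione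
Product: 6 tert-butyl (3R)-4-acetyl-3-{[(tert-butyldimethylsilyl)oxy]methyl}-4-methyl-2-methylidene-5-oxohexanoate
Conditions: (DHQD)2PHAL (10 mol %), PhCF3, rt
Reagents that add atoms: none
Why: Cinchona-amine-catalysed asymmetric allylic alkylation of a Morita–Baylis–Hillman carbonate (SN2′–SN2′ sequence): the chiral allylammonium ion is attacked at C9 on one face by the diketonate freed by tert-butoxide, so both enantiomers of 4 should converge on (R)-6, and C10 is not yet a stereocentre because its two acetyl groups are identical.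

Step 4
Reactants: 7 3-hydroxy-2,2-dimethylpropanal
Product: 8 (3E)-4-iodo-2,2-dimethylbut-3-en-1-ol
Conditions: CrCl2 (6 equiv), CHI3 (2 equiv), THF, 0 °C to rt
Reagents that add atoms: iodoform, IC(I)I
Why: Takai olefination converts the aldehyde into the (E)-vinyl iodide, the E geometry following from elimination of the geminal dichromium adduct with the bulky quaternary carbon anti to iodine.

Step 5
Reactants: 8 (3E)-4-iodo-2,2-dimethylbut-3-en-1-ol
Product: 9 (3E)-4-iodo-2,2-dimethylbut-3-enal
Conditions: Dess–Martin periodinane, NaHCO3, CH2Cl2, rt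
Reagents that add atoms: none
Why: Dess–Martin oxidation of the neopentyl primary alcohol gives the non-enolisable aldehyde and leaves the vinyl iodide untouched.

Step 6
Reactants: 6 tert-butyl (3R)-4-acetyl-3-{[(tert-butyldimethylsilyl)oxy]methyl}-4-methyl-2-methylidene-5-oxohexanoate; 9 (3E)-4-iodo-2,2-dimethylbut-3-enal
Product: 10 tert-butyl (2E,4E)-2-[(2R)-3-acetyl-1-[(tert-butyldimethylsilyl)oxy]-3-methyl-4-oxopentan-2-yl]-6,6-dimethyl-7-oxohepta-2,4-dienoate
Conditions: Pd(OAc)2 (5 mol %), Bu4NCl, NaHCO3, DMF, 40 °C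
Reagents that add atoms: none
Why: Heck reaction under Jeffery conditions: the vinylpalladium adds to the unsubstituted terminus of the 1,1-disubstituted acrylate and syn β-hydride elimination towards C7 should give the conjugated (2E,4E)-dienoate, which places C6 cis to C9 as the ring closure requires.

Step 7
Reactants: 10 tert-butyl (2E,4E)-2-[(2R)-3-acetyl-1-[(tert-butyldimethylsilyl)oxy]-3-methyl-4-oxopentan-2-yl]-6,6-dimethyl-7-oxohepta-2,4-dienoate
Product: 13 tert-butyl (1R,4aS,8aS)-1-{[(tert-butyldimethylsilyl)oxy]methyl}-5,5,8a-trimethyl-8-oxo-1,4,4a,5,8,8a-hexahydronaphthalene-2-carboxylate, via sodium enolate 11 (not isolated), via cyclohexene keto aldehyde 12 (not isolated)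
Conditions: NaOMe (1.1 equiv), THF (0.01 M), −20 °C to rt; then MeOH, 50 °C (one pot)
Reagents that add atoms: none
Why: Proposed new method: methoxide cleaves one acetyl group of the non-enolisable 1,3-diketone (retro-Claisen) and so unmasks the sodium enolate regiospecifically at C10; this enolate adds to C5, the δ-carbon of the tert-butyl dienoate, in a 1,6-conjugate addition, proton transfer then gives the C2 enolate, which adds to the C3 aldehyde, and E1cB loss of water from the aldol ends the cascade. The closest known reaction types are the Robinson-type Michael/aldol annulation of ketones with enals and the vinylogous Michael addition of ketone enolates to 2,4-dienoates; merging them into an α,α′-annulation of one ketone has not been shown, but each elementary step is standard enolate chemistry and the reversible, sterically demanding first addition is drained by the irreversible dehydration. Ring B closes in the 6-endo-trig mode (C5=C6 and C7=C8 both lie inside the forming ring, which the cis relation of C9 and C6 on C7=C8 allows) and ring A in the 6-exo-trig (enolexo) aldol mode. C5 and C10 are set in the chair-like transition state of the ring-B closure under control of the C9 stereocentre: the CH2OTBS group on C9, the enolate carbon C1 on C10 and the tert-alkyl chain on C5 (outside position of the E alkene) lie pseudo-equatorial and the C10 methyl axial, which should give 5α-H and 10β-CH3 and hence the trans ring fusion. The step needs the C10 enolate, not the C2 enolate, to make the first bond (the C2 enolate could reach C7 through a six-membered ring); this is secured by generating the enolate by deacylation with one equivalent of base in aprotic THF, where enolate equilibration is slow, and by the fact that C10 can reach only C5 (C7 or the ester carbon would need a four-membered ring). It also needs chemoselectivity against Claisen acylation and the final C7=C8 alkene position, secured by the tert-butyl ester and by base equilibration of the alkene into conjugation with it once methanol is added.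

Step 8
Reactants: 13 tert-butyl (1R,4aS,8aS)-1-{[(tert-butyldimethylsilyl)oxy]methyl}-5,5,8a-trimethyl-8-oxo-1,4,4a,5,8,8a-hexahydronaphthalene-2-carboxylate
Product: 14 tert-butyl (1R,4aS,8aS)-1-{[(tert-butyldimethylsilyl)oxy]methyl}-5,5,8a-trimethyl-8-oxo-1,4,4a,5,6,7,8,8a-octahydronaphthalene-2-carboxylate
Conditions: H2 (1 atm), Pd/C (5 wt %), EtOAc, rt, stopped after 1 equiv H2
Reagents that add atoms: none
Why: Heterogeneous hydrogenation should reduce the cis-disubstituted enone alkene C2=C3 much faster than the trisubstituted, ester-conjugated and hindered C7=C8 alkene.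

Step 9
Reactants: 14 tert-butyl (1R,4aS,8aS)-1-{[(tert-butyldimethylsilyl)oxy]methyl}-5,5,8a-trimethyl-8-oxo-1,4,4a,5,6,7,8,8a-octahydronaphthalene-2-carboxylate
Product: 15 (1R,4aS,8S,8aS)-8-{[(tert-butyldimethylsilyl)oxy]methyl}-7-(hydroxymethyl)-4,4,8a-trimethyl-1,2,3,4,4a,5,8,8a-octahydronaphthalen-1-ol
Conditions: LiAlH4, THF, 0 °C
Reagents that add atoms: none
Why: LiAlH4 reduces the conjugated tert-butyl ester to the allylic alcohol and the 1-ketone by axial hydride attack from the α face (anti to the axial C10 methyl, away from the C11 arm), which should give the equatorial 1β-alcohol.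

Step 10
Reactants: 15 (1R,4aS,8S,8aS)-8-{[(tert-butyldimethylsilyl)oxy]methyl}-7-(hydroxymethyl)-4,4,8a-trimethyl-1,2,3,4,4a,5,8,8a-octahydronaphthalen-1-ol
Product: 16 (1R,4aS,8S,8aS)-7,8-bis{[(tert-butyldimethylsilyl)oxy]methyl}-4,4,8a-trimethyl-1,2,3,4,4a,5,8,8a-octahydronaphthalen-1-ol
Conditions: TBSCl (1.1 equiv), imidazole, CH2Cl2, 0 °C
Reagents that add atoms: tert-butyldimethylsilyl chloride (TBSCl), CC(C)(C)[Si](C)(C)Cl
Why: Silylation is selective for the primary allylic hydroxyl over the hindered secondary C1 hydroxyl next to the quaternary C10.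

Step 11
Reactants: 16 (1R,4aS,8S,8aS)-7,8-bis{[(tert-butyldimethylsilyl)oxy]methyl}-4,4,8a-trimethyl-1,2,3,4,4a,5,8,8a-octahydronaphthalen-1-ol; 17 (2E)-3-(4-methoxyphenyl)prop-2-enoyl chloride
Product: 18 (1R,4aS,8S,8aS)-7,8-bis{[(tert-butyldimethylsilyl)oxy]methyl}-4,4,8a-trimethyl-1,2,3,4,4a,5,8,8a-octahydronaphthalen-1-yl (2E)-3-(4-methoxyphenyl)prop-2-enoate
Conditions: DMAP (1 equiv), Et3N, CH2Cl2, 40 °C
Reagents that add atoms: none
Why: DMAP-mediated acylation through the acylpyridinium ion esterifies the only free hydroxyl with retention at C1.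

Step 12
Reactants: 18 (1R,4aS,8S,8aS)-7,8-bis{[(tert-butyldimethylsilyl)oxy]methyl}-4,4,8a-trimethyl-1,2,3,4,4a,5,8,8a-octahydronaphthalen-1-yl (2E)-3-(4-methoxyphenyl)prop-2-enoate
Product: 19 (1R,4aS,8S,8aS)-7,8-bis(hydroxymethyl)-4,4,8a-trimethyl-1,2,3,4,4a,5,8,8a-octahydronaphthalen-1-yl (2E)-3-(4-methoxyphenyl)prop-2-enoate
Conditions: HF·pyridine, pyridine, THF, 0 °C to rt
Reagents that add atoms: none
Why: Fluoride cleavage of both primary silyl ethers under mildly acidic conditions should avoid acyl migration from O1 to O11.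

Step 13
Reactants: 19 (1R,4aS,8S,8aS)-7,8-bis(hydroxymethyl)-4,4,8a-trimethyl-1,2,3,4,4a,5,8,8a-octahydronaphthalen-1-yl (2E)-3-(4-methoxyphenyl)prop-2-enoate
Product: 20 (1R,4aS,8R,8aS)-7,8-diformyl-4,4,8a-trimethyl-1,2,3,4,4a,5,8,8a-octahydronaphthalen-1-yl (2E)-3-(4-methoxyphenyl)prop-2-enoate
Conditions: (COCl)2, DMSO, CH2Cl2, −78 °C; then Et3N, −78 to 0 °C
Reagents that add atoms: none
Why: Swern oxidation of the 11,12-diol: both hydroxyls are activated as alkoxysulfonium ions before base is added, so no lactol can form, and the 1,4-dialdehyde is released at low temperature without epimerisation at C9.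

**Compound list**
1 | tert-butyl prop-2-enoate | C=CC(=O)OC(C)(C)C | starting material
2 | 2-[(tert-butyldimethylsilyl)oxy]acetaldehyde | O=CCO[Si](C)(C)C(C)(C)C | starting material
3 | tert-butyl 4-[(tert-butyldimethylsilyl)oxy]-3-hydroxy-2-methylidenebutanoate (racemic) | C=C(C(=O)OC(C)(C)C)C(O)CO[Si](C)(C)C(C)(C)C | intermediate
4 | tert-butyl 3-[(tert-butoxycarbonyl)oxy]-4-[(tert-butyldimethylsilyl)oxy]-2-methylidenebutanoate (racemic) | C=C(C(=O)OC(C)(C)C)C(OC(=O)OC(C)(C)C)CO[Si](C)(C)C(C)(C)C | intermediate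
5 | 3-methylpentane-2,4-dione | CC(=O)C(C)C(C)=O | starting material
6 | tert-butyl (3R)-4-acetyl-3-{[(tert-butyldimethylsilyl)oxy]methyl}-4-methyl-2-methylidene-5-oxohexanoate | C=C(C(=O)OC(C)(C)C)[C@H](CO[Si](C)(C)C(C)(C)C)C(C)(C(C)=O)C(C)=O | intermediate
7 | 3-hydroxy-2,2-dimethylpropanal | CC(C)(CO)C=O | starting material
8 | (3E)-4-iodo-2,2-dimethylbut-3-en-1-ol | CC(C)(CO)/C=C/I | intermediate
9 | (3E)-4-iodo-2,2-dimethylbut-3-enal | CC(C)(C=O)/C=C/I | intermediate
10 | tert-butyl (2E,4E)-2-[(2R)-3-acetyl-1-[(tert-butyldimethylsilyl)oxy]-3-methyl-4-oxopentan-2-yl]-6,6-dimethyl-7-oxohepta-2,4-dienoate | CC(C)(C)OC(=O)/C(=C/C=C/C(C)(C)C=O)[C@H](CO[Si](C)(C)C(C)(C)C)C(C)(C(C)=O)C(C)=O | intermediate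
11 | sodium enolate (C10=C1–O−, geometry not defined) of tert-butyl (2E,4E)-2-[(2R)-1-[(tert-butyldimethylsilyl)oxy]-3-methyl-4-oxopentan-2-yl]-6,6-dimethyl-7-oxohepta-2,4-dienoate | CC(C)(C)OC(=O)/C(=C/C=C/C(C)(C)C=O)[C@H](CO[Si](C)(C)C(C)(C)C)C(C)=C(C)[O-].[Na+] | intermediate
12 | tert-butyl (4S,5S,6R)-5-acetyl-6-{[(tert-butyldimethylsilyl)oxy]methyl}-5-methyl-4-(2-methyl-1-oxopropan-2-yl)cyclohex-1-ene-1-carboxylate | CC(=O)[C@]1(C)[C@@H](CO[Si](C)(C)C(C)(C)C)C(C(=O)OC(C)(C)C)=CC[C@H]1C(C)(C)C=O | intermediate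
13 | tert-butyl (1R,4aS,8aS)-1-{[(tert-butyldimethylsilyl)oxy]methyl}-5,5,8a-trimethyl-8-oxo-1,4,4a,5,8,8a-hexahydronaphthalene-2-carboxylate | O=C2C=CC(C)(C)[C@@H]3CC=C(C(=O)OC(C)(C)C)[C@H](CO[Si](C)(C)C(C)(C)C)[C@@]23C | intermediate
14 | tert-butyl (1R,4aS,8aS)-1-{[(tert-butyldimethylsilyl)oxy]methyl}-5,5,8a-trimethyl-8-oxo-1,4,4a,5,6,7,8,8a-octahydronaphthalene-2-carboxylate | O=C2CCC(C)(C)[C@@H]3CC=C(C(=O)OC(C)(C)C)[C@H](CO[Si](C)(C)C(C)(C)C)[C@@]23C | intermediate
15 | (1R,4aS,8S,8aS)-8-{[(tert-butyldimethylsilyl)oxy]methyl}-7-(hydroxymethyl)-4,4,8a-trimethyl-1,2,3,4,4a,5,8,8a-octahydronaphthalen-1-ol | O[C@@H]2CCC(C)(C)[C@@H]3CC=C(CO)[C@H](CO[Si](C)(C)C(C)(C)C)[C@@]23C | intermediate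
16 | (1R,4aS,8S,8aS)-7,8-bis{[(tert-butyldimethylsilyl)oxy]methyl}-4,4,8a-trimethyl-1,2,3,4,4a,5,8,8a-octahydronaphthalen-1-ol | O[C@@H]2CCC(C)(C)[C@@H]3CC=C(CO[Si](C)(C)C(C)(C)C)[C@H](CO[Si](C)(C)C(C)(C)C)[C@@]23C | intermediate
17 | (2E)-3-(4-methoxyphenyl)prop-2-enoyl chloride | COc1ccc(/C=C/C(Cl)=O)cc1 | starting material
18 | (1R,4aS,8S,8aS)-7,8-bis{[(tert-butyldimethylsilyl)oxy]methyl}-4,4,8a-trimethyl-1,2,3,4,4a,5,8,8a-octahydronaphthalen-1-yl (2E)-3-(4-methoxyphenyl)prop-2-enoate | COc1ccc(/C=C/C(=O)O[C@@H]2CCC(C)(C)[C@@H]3CC=C(CO[Si](C)(C)C(C)(C)C)[C@H](CO[Si](C)(C)C(C)(C)C)[C@@]23C)cc1 | intermediate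
19 | (1R,4aS,8S,8aS)-7,8-bis(hydroxymethyl)-4,4,8a-trimethyl-1,2,3,4,4a,5,8,8a-octahydronaphthalen-1-yl (2E)-3-(4-methoxyphenyl)prop-2-enoate | COc1ccc(/C=C/C(=O)O[C@@H]2CCC(C)(C)[C@@H]3CC=C(CO)[C@H](CO)[C@@]23C)cc1 | intermediate
20 | (1R,4aS,8R,8aS)-7,8-diformyl-4,4,8a-trimethyl-1,2,3,4,4a,5,8,8a-octahydronaphthalen-1-yl (2E)-3-(4-methoxyphenyl)prop-2-enoate | COc1ccc(/C=C/C(=O)O[C@@H]2CCC(C)(C)[C@@H]3CC=C(C=O)[C@H](C=O)[C@@]23C)cc1 | target

**Step count**
Total: 13 steps. Longest linear sequence: 11 steps (steps 1, 2, 3, 6, 7, 8, 9, 10, 11, 12, 13).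

**Steps most likely to fail**

Step 7 (Proposed new method). Three processes could defeat it. The first conjugate addition joins a fully substituted enolate carbon to a carbon next to the quaternary C4 and may stay on the open-chain side (retro-Michael). Proton transfer may give the C2 enolate before ring B has closed, and this enolate adds 1,4 to C7. The ester dienolate formed after ring closure may add reversibly to the C3 aldehyde. The fallback replaces the polar ring-B closure by a radical one and separates the two bond formations. It sets out from 10. Deacylation with NaOMe in THF at 0 °C and trapping of the regiodefined enolate with PhSeBr at −78 °C should give tert-butyl (2E,4E)-2-[(2R)-1-[(tert-butyldimethylsilyl)oxy]-3-methyl-4-oxo-3-(phenylselanyl)pentan-2-yl]-6,6-dimethyl-7-oxohepta-2,4-dienoate F1. Slow addition of Bu3SnH with AIBN in benzene at 80 °C generates the tertiary α-keto radical at C10. It should close ring B by addition to the diene terminus C5 (the known 6-endo cyclisation of α-carbonyl radicals onto dienes, which gives the ester-stabilised allyl radical), and hydrogen transfer then gives keto aldehyde 12, now isolated. Piperidinium acetate in benzene at 80 °C then effects the aldol condensation, and the route is rejoined at 13.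

Step 3. The allylic alkylation joins a fully substituted nucleophilic carbon to a secondary carbon of an aliphatic Morita–Baylis–Hillman carbonate; slow turnover and poor facial selectivity are the likely failures. The fallback sets the same centre by iminium catalysis and builds the acrylate afterwards. It sets out from 5. Conjugate addition of 5 to (2E)-4-[(tert-butyldimethylsilyl)oxy]but-2-enal under a diarylprolinol silyl ether catalyst (enantiomer chosen for the required face) should give (3S)-4-acetyl-3-{[(tert-butyldimethylsilyl)oxy]methyl}-4-methyl-5-oxohexanal F2. α-Methylenation with aqueous formaldehyde, pyrrolidine and propionic acid gives (3S)-4-acetyl-3-{[(tert-butyldimethylsilyl)oxy]methyl}-4-methyl-2-methylidene-5-oxohexanal F3. Pinnick oxidation (NaClO2, NaH2PO4, 2-methylbut-2-ene) gives (3R)-4-acetyl-3-{[(tert-butyldimethylsilyl)oxy]methyl}-4-methyl-2-methylidene-5-oxohexanoic acid F4. Esterification with tert-butyl 2,2,2-trichloroacetimidate rejoins the route at 6.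

Step 11. Acyl transfer to the C1 hydroxyl is slow because it sits next to the quaternary C10 and close to the C11 silyloxymethyl arm; forcing conditions invite silyl migration or elimination. The fallback brings in a small acyl group first and builds the cinnamate on the molecule. It sets out from 16. Coupling with 2-(diethoxyphosphoryl)acetic acid (DCC, DMAP, CH2Cl2) should give (1R,4aS,8S,8aS)-7,8-bis{[(tert-butyldimethylsilyl)oxy]methyl}-4,4,8a-trimethyl-1,2,3,4,4a,5,8,8a-octahydronaphthalen-1-yl 2-(diethoxyphosphoryl)acetate F5. Horner–Wadsworth–Emmons olefination with 4-methoxybenzaldehyde (LiCl, DBU, MeCN) gives the (E)-cinnamate and rejoins the route at 18.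

**Further compounds**
F1 | step 7 | tert-butyl (2E,4E)-2-[(2R)-1-[(tert-butyldimethylsilyl)oxy]-3-methyl-4-oxo-3-(phenylselanyl)pentan-2-yl]-6,6-dimethyl-7-oxohepta-2,4-dienoate (both epimers at the selenium-bearing carbon) | CC(C)(C)OC(=O)/C(=C/C=C/C(C)(C)C=O)[C@H](CO[Si](C)(C)C(C)(C)C)C(C)([Se]c1ccccc1)C(C)=O
F2 | step 3 | (3S)-4-acetyl-3-{[(tert-butyldimethylsilyl)oxy]methyl}-4-methyl-5-oxohexanal | O=CC[C@H](CO[Si](C)(C)C(C)(C)C)C(C)(C(C)=O)C(C)=O
F3 | step 3 | (3S)-4-acetyl-3-{[(tert-butyldimethylsilyl)oxy]methyl}-4-methyl-2-methylidene-5-oxohexanal | C=C(C=O)[C@H](CO[Si](C)(C)C(C)(C)C)C(C)(C(C)=O)C(C)=O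
F4 | step 3 | (3R)-4-acetyl-3-{[(tert-butyldimethylsilyl)oxy]methyl}-4-methyl-2-methylidene-5-oxohexanoic acid | C=C(C(=O)O)[C@H](CO[Si](C)(C)C(C)(C)C)C(C)(C(C)=O)C(C)=O
F5 | step 11 | (1R,4aS,8S,8aS)-7,8-bis{[(tert-butyldimethylsilyl)oxy]methyl}-4,4,8a-trimethyl-1,2,3,4,4a,5,8,8a-octahydronaphthalen-1-yl 2-(diethoxyphosphoryl)acetate | CCOP(=O)(OCC)CC(=O)O[C@@H]2CCC(C)(C)[C@@H]3CC=C(CO[Si](C)(C)C(C)(C)C)[C@H](CO[Si](C)(C)C(C)(C)C)[C@@]23C
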